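**Retrosynthetic overview**

- The strategy rests on the quaternary C5 of ring A (C3a, C4, C5, C6, C7, C7a), which carries two identical prenyl groups between the C4 carbonyl and the C6 enol. Cutting both C5–CH2 bonds re-aromatises ring A to the (R)-4,6-dihydroxy-7-isovaleryl-2,3-dihydrobenzofuran 9, in which C5 is the only unsubstituted ring carbon, plus two equivalents of prenyl bromide 4.
- 9 comes from its bis-MOM ether 8. The O1–C2 bond of 8 is made by 5-exo opening of the (S)-epoxide 7 by the phenol that lies between the acyl group and the side chain, with inversion to (R) at C2.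
- 7 comes from Shi epoxidation of the mono-prenyl ketone 6, which derives from phloroglucinol 1 by Friedel–Crafts acylation with 2, C-prenylation with 4 and selective bis-MOM protection.
- Ring order: ring A is supplied aromatic by phloroglucinol, the dihydrofuran ring (O1, C2, C3, C3a, C7a) is closed in step 4, and the last step closes no ring but dearomatises ring A.

Key step: step 6

Remark: the D-fructose-derived Shi ketone is taken to convert ArCH2CH=CMe2 into the (R)-epoxide, in the same facial sense as for trans-disubstituted olefins, so its L-enantiomer is used to reach the (S)-epoxide. Bicyclic compounds carry benzofuran numbering; monocyclic ones count the acyl-bearing carbon as C1.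

**Route**

Step 1
Reactants: 1 phloroglucinol; 2 isovaleryl chloride
Product: 3 1-(2,4,6-trihydroxyphenyl)-3-methylbutan-1-one (phlorisovalerophenone)
Conditions: AlCl3 (3 equiv), CH2Cl2/MeNO2, 0 °C → rt; then ice/aq. HCl
Reagents that add atoms: none
Why: Friedel–Crafts acylation of the symmetric triol can give only one regioisomer, and the chelated, deactivated aryl ketone should resist a second acylation.

Step 2
Reactants: 3 phlorisovalerophenone; 4 prenyl bromide
Product: 5 1-[2,4,6-trihydroxy-3-(3-methylbut-2-en-1-yl)phenyl]-3-methylbutan-1-one
Conditions: 4 (0.9 equiv), 10% aq. KOH, 0 °C; then 1 M HCl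
Reagents that add atoms: none
Why: Phenoxide C-alkylation (SN2 on the allylic bromide) is favoured in water because the hydrogen-bonded oxyanions are shielded from O-alkylation, the two free ring positions of 3 are equivalent, and a deficit of bromide at low temperature should hold the reaction mainly at the mono-prenyl stage with unreacted 3 recoverable.

Step 3
Reactants: 5 mono-prenyl triol
Product: 6 1-[2-hydroxy-4,6-bis(methoxymethoxy)-3-(3-methylbut-2-en-1-yl)phenyl]-3-methylbutan-1-one
Conditions: MOMCl (2.1 equiv), i-Pr2NEt, CH2Cl2, 0 °C → rt
Reagents that add atoms: chloromethyl methyl ether (MOMCl), COCCl, for the C4 ether; a second equivalent of chloromethyl methyl ether, COCCl, for the C6 ether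
Why: In this O-alkylation (MOM acetal formation) the non-chelated C4 hydroxyl para to the ketone should react first and the less hindered C6 hydroxyl second, so that the C2 hydroxyl wedged between the prenyl and acyl groups and hydrogen-bonded to the carbonyl stays free, which is the oxygen that must become O1.

Step 4
Reactants: 6 bis-MOM prenyl phenol
Product: 8 1-[(2R)-2-(2-hydroxypropan-2-yl)-4,6-bis(methoxymethoxy)-2,3-dihydro-1-benzofuran-7-yl]-3-methylbutan-1-one, via (S)-epoxide 7 (not isolated)
Conditions: L-fructose-derived Shi ketone (1,2:4,5-di-O-isopropylidene-β-L-erythro-2,3-hexodiulo-2,6-pyranose, 0.3 equiv; commercial or made from L-sorbose), Oxone (2KHSO5·KHSO4·K2SO4), K2CO3, Bu4NHSO4, MeCN/CH2(OMe)2/aq. Na2B4O7 buffer (pH 10.5), 0 °C; then K2CO3, MeOH, rt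
Reagents that add atoms: Oxone, active component potassium peroxymonosulfate KHSO5, [K+].[O-]S(=O)(=O)OO
Why: Shi asymmetric epoxidation through the spiro dioxirane transition state of the L-ketone should deliver oxygen to the face of the trisubstituted olefin that gives the (S)-epoxide, and under base the C2 phenoxide then opens it by 5-exo-tet SN2 attack at the secondary carbon with inversion, which sets (R) at C2 of the dihydrobenzofuran, turns the epoxide oxygen into the tertiary alcohol and avoids the acid-promoted 6-endo chroman pathway.

Step 5
Reactants: 8 bis-MOM dihydrobenzofuran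
Product: 9 1-[(2R)-4,6-dihydroxy-2-(2-hydroxypropan-2-yl)-2,3-dihydro-1-benzofuran-7-yl]-3-methylbutan-1-one
Conditions: 3 M aq. HCl, MeOH, 40 °C
Reagents that add atoms: none
Why: Acid-catalysed acetal cleavage (transacetalisation to methanol) should free both phenols while the ring aryl alkyl ether survives, the tertiary alcohol is protected from ionisation by the adjacent C2–O1 oxygen, and C2 is neither benzylic nor enolisable.

Step 6
Reactants: 9 dihydroxy dihydrobenzofuran; 4 prenyl bromide (first equivalent)
Product: 11 (2R)-6-hydroxy-2-(2-hydroxypropan-2-yl)-7-(3-methylbutanoyl)-5,5-bis(3-methylbut-2-en-1-yl)-2,3-dihydro-1-benzofuran-4(5H)-one, via 5-prenyl phenol 10 (not isolated)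
Conditions: NaOMe (3 equiv), MeOH, −10 → 0 °C, 4 (2.3 equiv in all, slow addition); then 1 M HCl to pH 3
Reagents that add atoms: prenyl bromide, the second equivalent of 4, which supplies the second prenyl group at C5, CC(C)=CCBr
Why: The dianion of 9 should attack the first equivalent of prenyl bromide through C5 in an SN2 reaction and tautomerise back to the arene as 5-prenyl phenol 10, whose dianion is alkylated by the second equivalent at the same carbon, this time breaking aromaticity to give the enolate of 11 that the acid work-up protonates. The closest known reaction type is the alkylative dearomatisation of acylphloroglucinols with prenyl bromide and alkoxide base, which converts deoxyhumulones into lupulone-type beta-acids. No ring is closed and no stereocentre is created, since C5 ends with two identical groups, and the C2 centre is remote and not epimerisable under these conditions. The step needs carbon over oxygen alkylation and, for the second alkylation, C5 over the other oxygen-flanked ring carbons C3a and C7. Hydrogen-bonding methanol and sodium ion pairing shield the oxyanions, and C5 is the only ring carbon ortho to both oxyanions (O4 and O6), whereas C3a is ortho to one only and C7 bears the electron-withdrawing acyl group; attack at C5 alone leads to an anion delocalised over O4, O6 and the acyl oxygen. The tertiary alcohol stays un-ionised in methanol and should not be alkylated.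

**Compound list**

1 | phloroglucinol | Oc1cc(O)cc(O)c1 | starting material
2 | isovaleryl chloride | CC(C)CC(=O)Cl | starting material
3 | 1-(2,4,6-trihydroxyphenyl)-3-methylbutan-1-one | CC(C)CC(=O)c1c(O)cc(O)cc1O | intermediate
4 | prenyl bromide (1-bromo-3-methylbut-2-ene) | CC(C)=CCBr | starting material
5 | 1-[2,4,6-trihydroxy-3-(3-methylbut-2-en-1-yl)phenyl]-3-methylbutan-1-one | CC(C)CC(=O)c1c(O)cc(O)c(CC=C(C)C)c1O | intermediate
6 | 1-[2-hydroxy-4,6-bis(methoxymethoxy)-3-(3-methylbut-2-en-1-yl)phenyl]-3-methylbutan-1-one | CC(C)CC(=O)c1c(OCOC)cc(OCOC)c(CC=C(C)C)c1O | intermediate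
7 | 1-[3-{[(2S)-3,3-dimethyloxiran-2-yl]methyl}-2-hydroxy-4,6-bis(methoxymethoxy)phenyl]-3-methylbutan-1-one | CC(C)CC(=O)c1c(OCOC)cc(OCOC)c(C[C@@H]2OC2(C)C)c1O | intermediate
8 | 1-[(2R)-2-(2-hydroxypropan-2-yl)-4,6-bis(methoxymethoxy)-2,3-dihydro-1-benzofuran-7-yl]-3-methylbutan-1-one | CC(C)CC(=O)c1c(OCOC)cc(OCOC)c2C[C@H](C(C)(C)O)Oc12 | intermediate
9 | 1-[(2R)-4,6-dihydroxy-2-(2-hydroxypropan-2-yl)-2,3-dihydro-1-benzofuran-7-yl]-3-methylbutan-1-one | CC(C)CC(=O)c1c(O)cc(O)c2C[C@H](C(C)(C)O)Oc12 | intermediate
10 | 1-[(2R)-4,6-dihydroxy-2-(2-hydroxypropan-2-yl)-5-(3-methylbut-2-en-1-yl)-2,3-dihydro-1-benzofuran-7-yl]-3-methylbutan-1-one | CC(C)CC(=O)c1c(O)c(CC=C(C)C)c(O)c2C[C@H](C(C)(C)O)Oc12 | intermediate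
11 | (2R)-6-hydroxy-2-(2-hydroxypropan-2-yl)-7-(3-methylbutanoyl)-5,5-bis(3-methylbut-2-en-1-yl)-2,3-dihydro-1-benzofuran-4(5H)-one | CC(C)=CCC1(CC=C(C)C)C(=O)C2=C(O[C@@H](C(C)(C)O)C2)C(C(=O)CC(C)C)=C1O | target

**Step count and risks**

Total step count: 6. Longest linear sequence: 6 steps, from phloroglucinol 1 to 11.

Steps most likely to fail:

1. Step 6. Oxygen alkylation, ipso-alkylation at C3a, or stalling after the first alkylation may compete with the second bond formation at C5. Fallback: setting out from 9, a Tsuji–Trost double allylation with two equivalents of allyl methyl carbonate and Pd(PPh3)4 in THF should give the 5,5-diallyl dienone F1. Any O-allyl ether re-ionises on zerovalent palladium, so material is returned to the C-allylation pathway. Cross-metathesis of both terminal olefins of F1 with excess 2-methyl-2-butene and second-generation Grubbs catalyst, RuCl2(=CHPh)(H2IMes)(PCy3), in CH2Cl2 at 40 °C then returns to the route at 11.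

2. Step 2. Alkylation may run on past the mono-prenyl stage, with loss of material in the separation; step 3 adds a further uncertainty over which chelated hydroxyl is protected. Fallback: setting out from 3, MOMCl and i-Pr2NEt should give the 2-hydroxy-4,6-bis(methoxymethoxy) ketone F2, whose structure is unambiguous by symmetry. Palladium-catalysed O-alkylation with tert-butyl 2-methylbut-3-en-2-yl carbonate and Pd(PPh3)4 in THF at 0 °C should give the 1,1-dimethylallyl aryl ether F3. Aromatic Claisen rearrangement of F3 in toluene at 110 °C moves the allyl group, inverted to a normal prenyl group, to the only open ortho carbon. This returns to the route at 6 and bypasses 5 and the regiochemical question of step 3.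

3. Step 4. The electron-rich free phenolate may be oxidised under the dioxirane conditions, the epoxide may open in the 6-endo mode before work-up, or facial selectivity may be insufficient. Fallback: setting out from 6, silylation with TBSOTf and 2,6-lutidine in CH2Cl2 should give the aryl silyl ether F4. Shi epoxidation of F4 with the same L-ketone gives the isolable (S)-epoxide F5, whose purity can be secured before ring closure. Treatment of F5 with Bu4NF in THF releases the phenoxide, which closes the ring by the same 5-exo opening with inversion and returns to the route at 8.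

**Further compounds**

F1 | step 6 | (2R)-6-hydroxy-2-(2-hydroxypropan-2-yl)-7-(3-methylbutanoyl)-5,5-di(prop-2-en-1-yl)-2,3-dihydro-1-benzofuran-4(5H)-one | C=CCC1(CC=C)C(=O)C2=C(O[C@@H](C(C)(C)O)C2)C(C(=O)CC(C)C)=C1O
F2 | step 2 | 1-[2-hydroxy-4,6-bis(methoxymethoxy)phenyl]-3-methylbutan-1-one | CC(C)CC(=O)c1c(O)cc(OCOC)cc1OCOC
F3 | step 2 | 1-[2,4-bis(methoxymethoxy)-6-(2-methylbut-3-en-2-yloxy)phenyl]-3-methylbutan-1-one | CC(C)CC(=O)c1c(OCOC)cc(OCOC)cc1OC(C)(C)C=C
F4 | step 4 | 1-[2-(tert-butyldimethylsilyloxy)-4,6-bis(methoxymethoxy)-3-(3-methylbut-2-en-1-yl)phenyl]-3-methylbutan-1-one | CC(C)CC(=O)c1c(OCOC)cc(OCOC)c(CC=C(C)C)c1O[Si](C)(C)C(C)(C)C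
F5 | step 4 | 1-[2-(tert-butyldimethylsilyloxy)-3-{[(2S)-3,3-dimethyloxiran-2-yl]methyl}-4,6-bis(methoxymethoxy)phenyl]-3-methylbutan-1-one | CC(C)CC(=O)c1c(OCOC)cc(OCOC)c(C[C@@H]2OC2(C)C)c1O[Si](C)(C)C(C)(C)C
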